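Each catalyst had to go round 16.7 times to clear the charge, so I reckoned the time of one round.

all flasks: substrate 5.0 × 10⁻⁴ M; reagent 0.600 mM; free catalyst 30 µM

| run | time |
|---|---|
| Sunday's | 150 s |
| Friday's | 50 s |

    reagent + free catalyst → catalyst intermediate A (k1 = 4000 /M/s)
    catalyst intermediate A → catalyst intermediate B (k2 = 99 /s)
    substrate + catalyst intermediate B → catalyst intermediate C (k3 = 4300 /M/s)
    catalyst intermediate C ⇌ catalyst intermediate D (K4 = 0.90, k4 = 85 /s)
    catalyst intermediate D → free catalyst + product (k5 = 0.36 /s)
    crystals ⇌ product, rate k6*(cs6 - [product]) while solid is left; crystals form when [product] > cs6 (cs6 = 0.32 mM, k6 = 0.94 /s)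

- which of these there is most of at the end, counted by the substrate in it, Sunday's (catalyst intermediate D / product / catalyst intermediate C / substrate)
- which of these there is most of at the end, counted by the substrate in it, Friday's (catalyst intermediate D / product / catalyst intermediate C / substrate)
- amount of the one of these that there is most of at the end, in percent of the substrate charged, Sunday's
- amount of the one of these that there is most of at the end, in percent of the substrate charged, Friday's

Substrate is the limiting reagent, with 5.0 × 10⁻⁴ M against 0.600 mM of reagent. Product is counted with its crystals, so I left step 6 out of the reckoning. Here is my ladder, in waits at the charged concentrations.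

1. Catalyst intermediate A became catalyst intermediate B in about 0.0101 s, and catalyst intermediate C became catalyst intermediate D in about 0.0118 s. So C and D stood in their equilibrium ratio while D slowly left.

2. Free catalyst met reagent in 0.417 s, and catalyst intermediate B met substrate in 0.465 s.

3. Catalyst intermediate D left in 2.78 s, but the catalyst in the pair C and D sat as D for a share of 47.4%. The pair therefore held it for 5.86 s. This was the rate-limiting stretch and the resting state at the charge.

4. The waits summed to τ = 6.76 s, the cycle time at the charge. Dividing the catalyst charge by τ gave 4.44 µM/s of product.

5. Holding that rate over 50 s, I reckoned 44.4% of the charge as product in Friday's flask. With 5.21% of the charge bound in the pair, that put 50.4% as substrate, so in my reckoning substrate led.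

6. At the far end, on Sunday's, the wait for substrate grows as substrate falls, with a time constant of 7.75 s for the tail. Joining both ends, the run time is a fixed part, 97.9 s, plus a logarithm for the fall of reagent and one for the fall of substrate. Taking reagent down by the substrate charge, to 0.100 mM with the share held by the catalyst left out, cost 14.9 s. By my reckoning the rest of 150 s left 0.828% of the substrate on Sunday's, so I put product in the lead there.

The forecast said product at 99.4% (98% to 99.9%) on Sunday's, and substrate at 53% (49% to 57%) on Friday's. Its grounds: “slowing as substrate and reagent are used up”. Its Friday's substrate stood higher than my 50.4%.

The simulation gave product at 98.3% on Sunday's, and substrate at 53.5% on Friday's, both inside the forecast's ranges.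

Friday's flask held 41.8% of product against my 44.4% from τ. The catalyst charge does not enter τ, so I used the same 6.76 s for the neighbour, which is Friday's flask with 1.8 × 10⁻⁵ M of free catalyst. It gave 2.66 µM/s, and so 26.6% of the charge as product over 50 s. That neighbour flask held 25.6% of product, with 71.4% of its substrate left.

The constants used here are assumed; the rest is arithmetic.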